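The numbers in the tables stem from a simulated flask from invented constants; the scatter is artificial.

The constants of the two routes are not given, but their ratio can be read from the runs, and that ratio is what we reckon with here.

| flask | L | Z | remark | time |
|---|---|---|---|---|
| east | 0.020 M (fed, over 4.0 h) | 0.90 µM | run made earlier |  |
| south-west | 0.020 M (fed, over 4.0 h) | 1.4 µM | run made earlier |  |
| south | 0.040 M (fed, over 4.0 h) | 0.64 µM | run made earlier |  |
| flask | 0.020 M (fed, over 4.0 h) | 0.64 µM |  | 15 d |

| run | time / d | L / % | Q / % |
|---|---|---|---|
| east | 1.25 | 0.6 | 79.7 |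
| east | 2.00 | 0 | 80.3 |
| east | 3.00 | 0.6 | 79.3 |
| east | 5.00 | 0 | 79.0 |
| east | 8.00 | 0 | 79.7 |
| east | 12.0 | 0 | 79.3 |
| east | 20.0 | 0 | 79.3 |
| south-west | 2.50 | 0.4 | 85.1 |
| south-west | 5.00 | 0 | 85.8 |
| south-west | 8.00 | 0.3 | 86.0 |
| south-west | 10.0 | 0.6 | 86.1 |
| south-west | 12.0 | 0.3 | 85.7 |
| south-west | 15.0 | 1.0 | 86.3 |
| south-west | 20.0 | 0 | 86.0 |
| south | 4.00 | 0 | 67.5 |
| south | 8.00 | 0 | 68.2 |
| south | 10.0 | 0 | 68.0 |
| south | 15.0 | 0.5 | 66.8 |
| south | 20.0 | 0 | 67.0 |

(scatter of a reading: 0.5 percentage points)

- a reading or a percentage of Q counts all its forms, free or not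
- the reaction counts as stopped when no species that holds the L changes by six tenths of a point or more over the second half of the time

* which holds at 15 d: what has brought the reaction to rest, or that it has not come to rest (forward and back rates have come level / all of L has reacted / it is still moving)
* how much of the L has reacted by 15 d
* how much Q there is at 15 d, in percent of the L charged
* amount of Q if the flask were left three thousand times as long, in percent of the L charged

In the east and south-west runs L reads 0 % and 0 % at 20.0 d, yet Q stands flat at 79.3 % and 86.0 %, so we read L as used up, with part of it gone by a side path. Two extreme versions can be solved in the head: without the side path Q reaches 100 %, and without Z none of the L becomes Q. To place the flask between them we take the split number, the lost share over the Q share multiplied by the amount of Z, at this charge and feed; the east and south-west runs average 0.231 µM. This selectivity factor suits logarithms: between those two runs the logarithm of lost over Q falls against that of Z with slope −1.07, near minus one within the scatter. In the flask, Z stands above the split number, at 2.77 times it, so the logarithm of lost over Q is −0.442, that ratio 0.362, and our Q 73.4 %. The south run, with a larger charge, is flat from 4.00 d, so we expect the flask at rest by 15 d, with 100 % reacted and Q unchanged on the long wait.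

The forecast says all of L has reacted, with 100 % reacted, 73.5 % of Q, and 73.5 % on the long wait, holding that “L is used up, and part of it is lost to a side path competing with the enzyme”.

In the flask all of L has reacted: 100 % has reacted, and Q, its solid form D counted in, stands at 72.7 % at 15 d and 72.7 % on the long wait.

    L + Z → Q + Z, rate k1*[L]*[Z]/(1 + ([L]/Km1) + ([Q]/Kp1)) (14.3 mM, 15.5 mM, k = 1.02 × 10⁶ M⁻¹ h⁻¹)
    L → E (k = 0.136 h⁻¹)
    D ⇌ Q, rate k3*(cs3 - [Q]) while solid is left; crystals form when [Q] > cs3 (solubility = 10.0 mM, k = 8.21 h⁻¹)

The shortfall of Q in the flask comes from the loss of L to E: the same run without that step gives 100 % of Q against 72.7 %. For a further flask, charged like this one but with 0.160 µM of Z, our split number gives lost over Q of 1.44 and Q of 40.9 %, and that flask holds 40.5 %.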